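Look into the closed, stirred vessel: a racemate of substrate, a single-handed coupling partner, a racemization catalyst, and an impurity that can spend that catalyst.

| flask | left-handed substrate | right-handed substrate | coupling partner | racemization catalyst | impurity | remark | time |
|---|---|---|---|---|---|---|---|
| blue | 0.10 M | 0.10 M | 0.56 M | 50 µM | 75 µM | run made earlier |  |
| ochre | 0.10 M | 0.10 M | 0.88 M | 50 µM | 75 µM | run made earlier |  |
| flask | 0.10 M | 0.10 M | 0.400 M | 50 µM | 75 µM |  | 2.0 h |

| run | time / h | left-handed product / % | right-handed product / % |
|---|---|---|---|
| blue | 0.200 | 48.1 | 30.1 |
| blue | 0.333 | 54.5 | 36.4 |
| blue | 0.500 | 56.6 | 40.3 |
| blue | 0.833 | 56.2 | 41.9 |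
| blue | 1.33 | 56.8 | 43.2 |
| blue | 2.50 | 56.4 | 44.3 |
| ochre | 0.167 | 51.9 | 36.4 |
| ochre | 0.500 | 56.1 | 43.3 |
| ochre | 0.833 | 56.1 | 43.3 |
| ochre | 1.33 | 55.2 | 44.3 |
| ochre | 2.00 | 55.9 | 44.4 |
| ochre | 2.50 | 55.6 | 43.8 |

(readings scatter by 0.5 percentage points)

- left-handed product and right-handed product together, in percent of the left-handed substrate and right-handed substrate charged together, at 2.0 h
- excess of left-handed product over right-handed product in the product at 2.0 h
- whether the exchange between left-handed substrate and right-handed substrate keeps pace with the reaction: how far the product's excess at 2.0 h gets from its value without exchange to its value with instant exchange (above 80% keeps pace, below 20% hardly takes part, else lags behind)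

- coupling partner is single-handed; left-handed substrate and right-handed substrate are mirror images of each other, charged as a racemate, each of them at the stated concentration
- the earlier runs were read with a standard deviation of 0.5 percentage points
- what may be going on: coupling partner + left-handed substrate -> left-handed product; coupling partner + right-handed substrate -> right-handed product; left-handed substrate + racemization catalyst <-> right-handed substrate + racemization catalyst; racemization catalyst + impurity -> spent catalyst; coupling partner -> decomposed reagent
- an excess is the difference of the two amounts in percent of their sum
- an excess is below zero if the other one leads
- the handed part of coupling partner does not stay in what it makes, so the products of the two hands are mirror images too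

Take the racemate as the zero of the scale. Without exchange, each product stops at half of the charge, so at full conversion the excess is zero. With instant exchange, the substrate stays racemic and the products keep the ratio of the two couplings, the selectivity factor. The first blue reading shows 1.60 to one, an excess of 23.0%; take that as a low mark for this end.

Place the real flask between these ends. The last blue and ochre readings give on average 6 percentage points for the crossover, the left-handed product above half the charge, which is the net substrate that changed hands. Ochre held 1.57 times the partner of blue, yet in these last readings the left-handed product of the two runs differs by 0.8 points, against a scatter of 0.5 points on each reading. So between these two runs the crossover stays near the scatter of the readings, and the racemization catalyst, charged below the impurity, may stop working early.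

The forecast gives a yield of 97.5% (94.5% to 99.5%) and an excess of 15.3% (12.8% to 18.5%), and says exchange lags behind: “Exchange therefore stops long before coupling does.” Carry the crossover to the flask, which has the same catalyst and impurity charges but less partner: as your own reckoning, twice the left-handed product minus the yield, over the yield, gives with the forecast's yield 14.9%, a little below the forecast's excess.

The flask gives a yield of 98.8%, an excess of 14.3%, and exchange lags behind, 34% of the way.

    coupling partner + left-handed substrate → left-handed product (k = 0.00750 M⁻¹ s⁻¹)
    coupling partner + right-handed substrate → right-handed product (k = 0.00330 M⁻¹ s⁻¹)
    left-handed substrate + racemization catalyst ⇌ right-handed substrate + racemization catalyst, rate k3*[racemization catalyst]*[left-handed substrate] forward; the back reaction follows from the equilibrium constant (k = 38.0 M⁻¹ s⁻¹)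
    racemization catalyst + impurity → spent catalyst (k = 46.0 M⁻¹ s⁻¹)
    coupling partner → decomposed reagent (k = 1.20 × 10⁻⁴ s⁻¹)

Read back from these two results, the flask's crossover is 6.5 points. The neighbouring flask holds 12.0 µM of racemization catalyst, with the impurity unchanged. Take the catalyst's life as unchanged and scale the crossover with the charge: 1.4 points. With the neighbouring flask's yield of 98.5%, that makes an excess of 4.44%. The neighbouring flask gives an excess of 4.10%, with 47.2% of right-handed product at 2.00 h.

All runs come from a simulation for an exercise, noise included.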